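- The peaks could not add up: in a closed flask nothing leaves, yet at 8.00 min the dawn run showed starting material, target and side product summing to 72.2%, and the autumn run at 8.00 min was missing 65.3%.

| flask | starting material | protic impurity | remark | time |
|---|---|---|---|---|
| dawn | 0.20 M | 0.066 M | run made earlier |  |
| autumn | 0.20 M | 0.20 M | run made earlier |  |
| alder | 0.20 M | 0.0600 M |  | 15 min |
| elm | 0.20 M | 0.0900 M |  | 15 min |
| ash | 0.20 M | 0.140 M |  | 15 min |

- dawn (time / min: starting material / %, target / %, side product / %): 1.33: 54.4, 26.6, 0; 2.50: 35.5, 37.3, 3.1; 4.00: 24.0, 47.0, 3.6; 5.00: 20.7, 48.9, 5.6; 6.00: 18.7, 51.2, 2.7; 8.00: 15.5, 52.0, 4.7
- autumn (time / min: starting material / %, target / %, side product / %): 0.667: 51.7, 15.3, 0; 1.00: 38.3, 17.2, 0.2; 1.50: 27.1, 22.1, 0.9; 2.50: 15.4, 27.2, 0; 5.00: 4.0, 30.0, 0.4; 8.00: 3.6, 27.6, 3.5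

(readings scatter by 1 percentage point)

- the earlier runs were read with a standard deviation of 1 percentage point

1. which of these there is most of at the end, counted by the starting material in it, alder (target / starting material / side product)
2. which of these there is most of at the end, counted by the starting material in it, elm (target / starting material / side product)
3. which of these there is most of at the end, counted by the starting material in it, ash (target / starting material / side product)
4. amount of the one of these that there is most of at the end, in percent of the starting material charged, alder
5. amount of the one of these that there is most of at the end, in percent of the starting material charged, elm
6. amount of the one of these that there is most of at the end, in percent of the starting material charged, ash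

- I set that loss against the protic impurity charged over the starting material charged: 33.0% in dawn, 100% in autumn, 30.0% in alder, 45.0% in elm and 70.0% in ash. I called this ratio the claim: the part of the starting material the impurity can take if each molecule takes one.
- For the first instants I read the split (a selectivity factor), the part lost per part of target. Per molar of impurity it read 10.8 /M in dawn and 10.8 /M in autumn. So I expected 0.649 in alder and 1.52 in ash at the start.
- For the middle I turned the dawn readings into times. Starting material took about 2.68 min to halve by making target, while impurity, with starting material held at its charge, took about 1.24 min to halve. Because impurity went faster, I expected the loss to come early. But the missing share in autumn read 65.3% of its claim at its last reading, so that claim stood partly unpaid then.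
- For the end I took from dawn the target's share of what was found, 72.0%. Since that share beat the rest, I expected target to lead in each flask. My reckoning, this share of what the claim spares, gave 50.4% for alder and 39.6% for elm. For ash it gave 21.6% with the claim paid in full and 39.1% if paid as in autumn.
- The forecast also chose target, at 54%, 43% and 32%, on the ground that missing material “levels off near the impurity charge”. It stood above my alder and elm figures  and inside my ash range .
- The flasks gave target first, at 51.1% in alder, 43.9% in elm and 33.5% in ash.

    starting material + by-product → side product (k = 0.00450 /M/s)
    starting material + protic impurity → quenched substrate (k = 0.0690 /M/s)
    starting material ⇌ target + by-product (K = 0.320 M, k = 0.00470 /s)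

- In alder, the quench ran while impurity lasted, leaving 4.51% of its charge at the end, and quenched substrate reached 28.6% against a claim of 30.0%. In ash, starting material was down to 4.91% with 16.2% of the impurity still there, and quenched substrate stood at 58.7% against a claim of 70.0%. Each moved alone, up or down by one common factor, alder's settings ranked protic impurity (4.4 points), then time (1 points), then starting material (0.29 points), and its target shifted 6 points at impurity charges of 0.0359 M and 0.0849 M.
- The neighbour flask is ash with 0.34 M of starting material, which cuts the claim to 41.2% and gives my reckoning 42.3% of target. Computed, quenched substrate reached 40.8%, 0.99% of the impurity remained, and target came to 39.0%, more than in ash.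

The numbers in the tables were generated by integration with constants of no real substance; the scatter is artificial.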